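**Retrosynthetic overview**

1. Ring A (C1–C5 and C9, the trione ring) is the unchanged carbon ring of phloroglucinol (1); the C1 acyl group comes from isobutyryl chloride (2) via ketone 3, and the C3 and C5 prenyl groups from prenyl bromide (4) via deoxycohumulone (5).
2. The whole C6–C7–C8 bridge, with the C7 prenyl group, the C7 stereocenter and the gem-dimethyl carbon, is the C10 skeleton of (R)-lavandulol (6), used as its triflate (7).
3. Key disconnections, both made in one flask: C5–C6 (alkylative dearomatization of flat, mirror-symmetric 5 by 7, giving dienone 8) and C1–C8 (light-driven cation–olefin closure onto the acyl-bearing carbon, giving target 9).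
4. Ring order: ring A is never constructed (it is the arene, dearomatized in the key step); ring B (C1, C9, C5, C6, C7, C8) is formed last.

Assumption: (R)-(−)-lavandulol (6, the natural enantiomer) is bought in high enantiomeric purity; C1–C9 are the bicyclo[3.3.1]nonane locants of the target and enols are drawn in the tautomer of the given SMILES.

**Route**

Step 1
Reactants: 1 phloroglucinol; 2 isobutyryl chloride
Product: 3 2-methyl-1-(2,4,6-trihydroxyphenyl)propan-1-one
Conditions: AlCl3 (3 equiv), PhNO2/CH2Cl2, 0 → 60 °C; ice/aq. HCl
Reagents that add atoms: none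
Why: Friedel–Crafts C-acylation of the very electron-rich arene; the AlCl3-complexed, hydrogen-bonded ketone is deactivated, so the reaction stops at mono-acylation, and no stereocenter is formed.

Step 2
Reactants: 3 2-methyl-1-(2,4,6-trihydroxyphenyl)propan-1-one; 4 prenyl bromide (2.1 equiv)
Product: 5 deoxycohumulone, 2-methyl-1-[2,4,6-trihydroxy-3,5-bis(3-methylbut-2-en-1-yl)phenyl]propan-1-one
Conditions: 10% aq. KOH, 0 °C, 2 h; aq. HCl
Reagents that add atoms: none
Why: Double C-alkylation of the phenolate in water (SN2), where the hydrogen-bonded oxygens leave the two unsubstituted ring carbons as the reactive sites; holding 4 near two equivalents limits the third, dearomatizing prenylation, and no stereocenter is formed.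

Step 3
Reactants: 6 (R)-lavandulol
Product: 7 (R)-lavandulyl triflate, (2R)-5-methyl-2-(prop-1-en-2-yl)hex-4-en-1-yl trifluoromethanesulfonate
Conditions: Tf2O (1.1 equiv), 2,6-lutidine (1.2 equiv), CH2Cl2, −78 °C, 15 min; cold pentane, short SiO2 plug, used at once
Reagents that add atoms: triflic anhydride, O=S(=O)(OS(=O)(=O)C(F)(F)F)C(F)(F)F
Why: O-sulfonylation of a primary alcohol at low temperature; the stereocenter is one carbon away from the reacting oxygen and is untouched, and the triflate is chosen because a β-branched primary electrophile needs this leaving group to alkylate a substituted ring carbon.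

Step 4
Reactants: 5 deoxycohumulone; 7 (R)-lavandulyl triflate (1.2 equiv)
Product: 9 (1R,5R,7S)-4-hydroxy-8,8-dimethyl-3,5,7-tris(3-methylbut-2-en-1-yl)-1-(2-methylpropanoyl)bicyclo[3.3.1]non-3-ene-2,9-dione (target), via dearomatized lavandulyl dienone 8 (not isolated)
Conditions: LiN(SiMe3)2 (3.1 equiv), THF, −78 °C; 7, −78 → −20 °C; AcOH (4 equiv); solvent switch to degassed PhMe (5 mM); hν (365 nm), 15 °C; chromatography
Reagents that add atoms: none
Why: Proposed new method: the lithium phenolate of mirror-symmetric 5 is C-alkylated by primary triflate 7 at one of its two equivalent prenyl-bearing carbons (alkylative dearomatization, SN2, the known reaction type for diprenyl acylphloroglucinols with primary alkyl triflates), and after protonation the hydrogen-bonded enol–acyl chromophore of 8 is excited so that its enol proton passes to the tethered isopropenyl group (excited-state intramolecular proton transfer, a photochemical Conia-ene equivalent known for aroyl analogues), the tertiary C8 cation then collapsing onto the adjacent acyl-bearing C1 and not onto the more nucleophilic prenyl-bearing C3 that ground-state acid would favour; new here are the aliphatic acyl chromophore and running both events without isolating 8; C7 is carried unchanged from 6, C5 is formed without facial control (both C6 epimers of 8, about 1:1), and because the bridge can only close on the face that carries the chain, through a chair with the C7 prenyl equatorial, only (6R)-8 gives (1R,5R,7S)-9, while the (6S) epimer ends as a separable C7-endo diastereomer and O-cyclized pyrans, so the yield ceiling of this step is about half.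

**Compound list**

1 | phloroglucinol (benzene-1,3,5-triol) | Oc1cc(O)cc(O)c1 | starting material
2 | isobutyryl chloride (2-methylpropanoyl chloride) | CC(C)C(Cl)=O | starting material
3 | 2-methyl-1-(2,4,6-trihydroxyphenyl)propan-1-one | CC(C)C(=O)c1c(O)cc(O)cc1O | intermediate
4 | prenyl bromide (1-bromo-3-methylbut-2-ene) | CC(C)=CCBr | starting material
5 | deoxycohumulone, 2-methyl-1-[2,4,6-trihydroxy-3,5-bis(3-methylbut-2-en-1-yl)phenyl]propan-1-one | CC(C)=CCc1c(O)c(CC=C(C)C)c(O)c(C(=O)C(C)C)c1O | intermediate
6 | (R)-lavandulol, (2R)-5-methyl-2-(prop-1-en-2-yl)hex-4-en-1-ol | CC(C)=CC[C@@H](CO)C(C)=C | starting material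
7 | (R)-lavandulyl triflate, (2R)-5-methyl-2-(prop-1-en-2-yl)hex-4-en-1-yl trifluoromethanesulfonate | CC(C)=CC[C@@H](COS(=O)(=O)C(F)(F)F)C(C)=C | intermediate
8 | (6R)-3,5-dihydroxy-6-[(2S)-5-methyl-2-(prop-1-en-2-yl)hex-4-en-1-yl]-4,6-bis(3-methylbut-2-en-1-yl)-2-(2-methylpropanoyl)cyclohexa-2,4-dien-1-one (formed together with its 6S epimer) | CC(C)=CCC1=C(O)[C@@](CC=C(C)C)(C[C@H](CC=C(C)C)C(C)=C)C(=O)C(C(=O)C(C)C)=C1O | intermediate
9 | (1R,5R,7S)-4-hydroxy-8,8-dimethyl-3,5,7-tris(3-methylbut-2-en-1-yl)-1-(2-methylpropanoyl)bicyclo[3.3.1]non-3-ene-2,9-dione | CC(C)=CCC1=C(O)[C@@]2(CC=C(C)C)C[C@H](CC=C(C)C)C(C)(C)[C@@](C(=O)C(C)C)(C1=O)C2=O | target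

**Step count**

Total steps: 4. Longest linear sequence: 3 (1 → 3 → 5 → 9); the side branch 6 → 7 is one step.

**Steps most likely to fail, with fallbacks**

Step 4 is the most exposed. The weakest part is the SN2 attack of an already substituted ring carbon on a β-branched triflate, where O-alkylation and elimination of 7 compete. The fallback reverses the order in which the arene is loaded, so that the hindered electrophile meets an unsubstituted ring carbon and the quaternary centre is made with reactive prenyl bromide. It sets out from 3, which is C-alkylated with 7 (LiN(SiMe3)2, THF, −78 → 0 °C, AcOH quench) at one free ring carbon to give 2-methyl-1-{2,4,6-trihydroxy-3-[(2S)-5-methyl-2-(prop-1-en-2-yl)hex-4-en-1-yl]phenyl}propan-1-one F1. F1 is then treated with 4 (2.2 equiv, aq. KOH, 0 °C). The first prenyl group goes to the last free ring carbon and gives the fully substituted arene 2-methyl-1-{2,4,6-trihydroxy-3-[(2S)-5-methyl-2-(prop-1-en-2-yl)hex-4-en-1-yl]-5-(3-methylbut-2-en-1-yl)phenyl}propan-1-one F2. The second prenylation is dearomatizing; the share that lands on the lavandulyl-bearing carbon comes back to the route at 8, and the isomer prenylated twice on the other carbon is removed by chromatography. Here 8 is isolated and irradiated in a separate operation to give 9. This fallback does not remove the C6-epimer issue or the dependence on the photochemical closure.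

Step 2 can stall at mixtures of mono-, di- and tri-prenylated material with O-prenyl ethers. The fallback separates carbon–carbon bond formation from installation of the trisubstituted alkene. It sets out from 3, which is C-allylated twice with prop-2-en-1-ol under Pd(PPh3)4 and Et3B (THF, rt; π-allyl electrophile under neutral conditions, water as the only by-product) to give 2-methyl-1-[2,4,6-trihydroxy-3,5-di(prop-2-en-1-yl)phenyl]propan-1-one F3. Cross-metathesis of F3 with excess 2-methylbut-2-ene (second-generation Grubbs catalyst, CH2Cl2, 40 °C) converts both allyl groups into prenyl groups and comes back to the route at 5.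

Step 3 can fail because the triflate ionizes or eliminates on concentration. The fallback replaces the short-lived sulfonate by a storable halide. It sets out from 6, which under Appel conditions (PPh3, I2, imidazole, CH2Cl2, 0 °C; stereocenter not involved) gives (2R)-1-iodo-5-methyl-2-(prop-1-en-2-yl)hex-4-ene F4. F4 replaces 7 in step 4 (LiN(SiMe3)2, THF–DMPU, 0 °C → rt), coming back to the route at 8, which is irradiated as before. The iodide is much less reactive than the triflate, so this alkylation will be slow.

**Further compounds**

F1 | step 4 | 2-methyl-1-{2,4,6-trihydroxy-3-[(2S)-5-methyl-2-(prop-1-en-2-yl)hex-4-en-1-yl]phenyl}propan-1-one | CC(C)C(=O)c1c(O)cc(O)c(C[C@H](CC=C(C)C)C(C)=C)c1O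
F2 | step 4 | 2-methyl-1-{2,4,6-trihydroxy-3-[(2S)-5-methyl-2-(prop-1-en-2-yl)hex-4-en-1-yl]-5-(3-methylbut-2-en-1-yl)phenyl}propan-1-one | CC(C)=CCc1c(O)c(C[C@H](CC=C(C)C)C(C)=C)c(O)c(C(=O)C(C)C)c1O
F3 | step 2 | 2-methyl-1-[2,4,6-trihydroxy-3,5-di(prop-2-en-1-yl)phenyl]propan-1-one | C=CCc1c(O)c(CC=C)c(O)c(C(=O)C(C)C)c1O
F4 | step 3 | (2R)-1-iodo-5-methyl-2-(prop-1-en-2-yl)hex-4-ene | CC(C)=CC[C@@H](CI)C(C)=C
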